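**Plan**
- Retrosynthesis cuts, in order: the epoxide oxygen (C4–O–C5); the C8–O ester bond (made with inversion); the lactone O6–C12 bond; then, in one stroke, C11–C12 and C6–C7, which opens the ten-membered carbocycle to an acyclic allenyl enal plus CO2; the chain is cut at C3–C4, C9–C10 and C1=C10.
- Enabling feature: the α-methylene-γ-butyrolactone ring (O6, C6, C7, C11, C12) shares its C6–C7 bond with the ten-membered ring, and C11 carries the exocyclic C13 methylene. C7=C11=C13 is therefore a terminal allene in disguise: its central carbon takes up CO2 (C12) and the resulting 2-carboxylato-allylnickel hands C7 to the C6 aldehyde at the other end of the chain.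
- Forward order: Z-iodo-olefination (C1=C10), alkenyllithium/epoxide union (C9–C10), organocopper/ynoate addition (C3–C4, sets C4=C5), alkyne then allene (C7=C11=C13), ring closure C6–C7 together with C11–C12 (step 12), lactone ring (step 13), ester, epoxide ring last.
- Stereochemistry: C8 is bought ((R)-glycidol, carried as the 8S epimer); C7 and C6 are relayed from C8 in the key step; C8 is then inverted to 8R by Mitsunobu acylation; C4/C5 come from hydroxyl-directed epoxidation on the outer face of the macrocycle; olefin geometries come from the Z-selective iodo-Wittig reaction and syn-carbocupration.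

Key step: step 12

Assumption: the target is read as the (1(10)Z,4S,5R,6S,7R,8R) germacranolide 4,5-epoxide whose O-8 carries (E)-4-hydroxytiglate; germacrane numbering (C1–C15) is used throughout.

**Step 1**
Reactants: 1 4-chlorobutanal
Product: 2 (2Z)-6-chloro-2-iodohex-2-ene
Conditions: EtPPh3I, n-BuLi, THF, 0 °C; I2, −78 °C; NaHMDS, −20 °C; then 1, −78 °C → rt
Reagents that add atoms: ethyltriphenylphosphonium iodide CC[P+](c1ccccc1)(c1ccccc1)c1ccccc1.[I-]; iodine II
Why: the iodo-Wittig (Stork–Zhao-type) olefination of an aldehyde with the α-iodo ylide is kinetically Z-selective, which puts iodine cis to the chain so that the C9 substituent introduced later ends cis to C2 (the 1(10)Z olefin).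

**Step 2**
Reactants: 3 (R)-glycidol
Product: 4 triethyl{[(2S)-oxiran-2-yl]methoxy}silane
Conditions: TESCl, imidazole, CH2Cl2, 0 °C
Reagents that add atoms: chlorotriethylsilane CC[Si](Cl)(CC)CC
Why: O-silylation of a primary alcohol leaves the stereocentre untouched (the descriptor changes from R to S only through the CIP priorities).

**Step 3**
Reactants: 2 (2Z)-6-chloro-2-iodohex-2-ene; 4 triethyl{[(2S)-oxiran-2-yl]methoxy}silane
Product: 6 (2S,4Z)-7-chloro-4-methyl-1-[(triethylsilyl)oxy]hept-4-en-2-ol, via (2E)-6-chlorohex-2-en-2-yllithium 5 (not isolated)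
Conditions: t-BuLi (2.1 equiv), Et2O, −78 °C; then 4, BF3·OEt2, −78 °C
Reagents that add atoms: none
Why: iodine–lithium exchange proceeds with retention of olefin geometry and the BF3-promoted epoxide opening by the alkenyllithium occurs at the terminal CH2 (C9), so C8 is carried over unchanged from glycidol.

**Step 4**
Reactants: 6 (2S,4Z)-7-chloro-4-methyl-1-[(triethylsilyl)oxy]hept-4-en-2-ol
Product: 7 (2S,4Z)-7-chloro-4-methyl-1,2-bis[(triethylsilyl)oxy]hept-4-ene
Conditions: TESCl, imidazole, DMAP (cat.), CH2Cl2, rt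
Reagents that add atoms: chlorotriethylsilane CC[Si](Cl)(CC)CC
Why: silylation of the secondary alcohol gives a bis-TES ether whose primary and secondary silyl ethers can be told apart in step 7.

**Step 5**
Reactants: 8 methyl 4-hydroxybut-2-ynoate
Product: 9 methyl 4-[(tert-butyldiphenylsilyl)oxy]but-2-ynoate
Conditions: TBDPSCl, imidazole, CH2Cl2, 0 °C → rt
Reagents that add atoms: tert-butyl(chloro)diphenylsilane CC(C)(C)[Si](Cl)(c1ccccc1)c1ccccc1
Why: silylation of the propargylic alcohol installs the robust C15 protecting group that stays until step 18.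

**Step 6**
Reactants: 7 (2S,4Z)-7-chloro-4-methyl-1,2-bis[(triethylsilyl)oxy]hept-4-ene; 9 methyl 4-[(tert-butyldiphenylsilyl)oxy]but-2-ynoate
Product: 12 methyl (2Z,6Z,9S)-3-{[(tert-butyldiphenylsilyl)oxy]methyl}-7-methyl-9,10-bis[(triethylsilyl)oxy]deca-2,6-dienoate, via alkylmagnesium chloride 10 (not isolated), via alkylcopper 11 (not isolated)
Conditions: Mg, THF, reflux; CuBr·SMe2, THF, −78 → −40 °C; then 9, −78 °C; MeOH/NH4Cl quench at −78 °C
Reagents that add atoms: none
Why: syn-carbocupration (conjugate addition) of the organocopper to the ynoate, followed by protonation of the alkenylcopper with retention at −78 °C, fixes C4=C5 with C3 trans to the ester carbon (C6) and the CH2OTBDPS group cis to it.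

**Step 7**
Reactants: 12 methyl (2Z,6Z,9S)-3-{[(tert-butyldiphenylsilyl)oxy]methyl}-7-methyl-9,10-bis[(triethylsilyl)oxy]deca-2,6-dienoate
Product: 13 methyl (2Z,6Z,9S)-3-{[(tert-butyldiphenylsilyl)oxy]methyl}-7-methyl-10-oxo-9-[(triethylsilyl)oxy]deca-2,6-dienoate
Conditions: (COCl)2, DMSO, CH2Cl2, −78 → −40 °C; Et3N, −78 → 0 °C
Reagents that add atoms: none
Why: under Swern conditions a primary triethylsilyl ether is cleaved by the chlorosulfonium reagent and oxidised directly to the aldehyde, while the secondary TES ether, the TBDPS ether and the ester should survive.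

**Step 8**
Reactants: 13 methyl (2Z,6Z,9S)-3-{[(tert-butyldiphenylsilyl)oxy]methyl}-7-methyl-10-oxo-9-[(triethylsilyl)oxy]deca-2,6-dienoate
Product: 14 methyl (2Z,6Z,9S)-3-{[(tert-butyldiphenylsilyl)oxy]methyl}-7-methyl-9-[(triethylsilyl)oxy]undeca-2,6-dien-10-ynoate
Conditions: dimethyl (1-diazo-2-oxopropyl)phosphonate, K2CO3, MeOH, 0 °C → rt
Reagents that add atoms: dimethyl (1-diazo-2-oxopropyl)phosphonate CC(=O)C(=[N+]=[N-])P(=O)(OC)OC
Why: the Seyferth–Gilbert homologation in its Ohira–Bestmann form converts the α-silyloxy aldehyde into the terminal alkyne (C7≡C11) under carbonate conditions mild enough to keep C8.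

**Step 9**
Reactants: 14 methyl (2Z,6Z,9S)-3-{[(tert-butyldiphenylsilyl)oxy]methyl}-7-methyl-9-[(triethylsilyl)oxy]undeca-2,6-dien-10-ynoate
Product: 16 methyl (2Z,6Z,9S)-3-{[(tert-butyldiphenylsilyl)oxy]methyl}-7-methyl-9-[(triethylsilyl)oxy]dodeca-2,6,10,11-tetraenoate, via propargylic dicyclohexylamine 15 (not isolated)
Conditions: (CH2O)n, CuI, Cy2NH, dioxane, reflux
Reagents that add atoms: formaldehyde (as paraformaldehyde) C=O
Why: the Crabbé homologation (Mannich reaction, then copper-mediated 1,5-hydride transfer and loss of the imine) turns the terminal alkyne into the terminal allene C7=C11=C13 without touching C8.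

**Step 10**
Reactants: 16 methyl (2Z,6Z,9S)-3-{[(tert-butyldiphenylsilyl)oxy]methyl}-7-methyl-9-[(triethylsilyl)oxy]dodeca-2,6,10,11-tetraenoate
Product: 17 (2Z,6Z,9S)-3-{[(tert-butyldiphenylsilyl)oxy]methyl}-7-methyl-9-[(triethylsilyl)oxy]dodeca-2,6,10,11-tetraen-1-ol
Conditions: DIBAL-H, CH2Cl2, −78 °C; Rochelle salt
Reagents that add atoms: none
Why: 1,2-reduction of the enoate to the allylic alcohol by DIBAL-H at low temperature leaves the allene, the olefins and the silyl ethers alone.

**Step 11**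
Reactants: 17 (2Z,6Z,9S)-3-{[(tert-butyldiphenylsilyl)oxy]methyl}-7-methyl-9-[(triethylsilyl)oxy]dodeca-2,6,10,11-tetraen-1-ol
Product: 18 (2Z,6Z,9S)-3-{[(tert-butyldiphenylsilyl)oxy]methyl}-7-methyl-9-[(triethylsilyl)oxy]dodeca-2,6,10,11-tetraenal
Conditions: MnO2, CH2Cl2, rt
Reagents that add atoms: none
Why: MnO2 oxidises the allylic alcohol selectively to the enal under neutral conditions that should not isomerise the C4=C5 bond.

**Step 12**
Reactants: 18 (2Z,6Z,9S)-3-{[(tert-butyldiphenylsilyl)oxy]methyl}-7-methyl-9-[(triethylsilyl)oxy]dodeca-2,6,10,11-tetraenal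
Product: 20 2-[(1S,2R,3Z,7Z,10S)-4-{[(tert-butyldiphenylsilyl)oxy]methyl}-2-hydroxy-8-methyl-10-[(triethylsilyl)oxy]cyclodeca-3,7-dien-1-yl]prop-2-enoic acid, via allylnickel carboxylate 19 (not isolated)
Conditions: Ni(cod)2 (1.5 equiv), DBU (6 equiv), CO2 (1 atm), THF (2 mM), 0 °C → rt; then cold 0.5 M HCl to pH 3
Reagents that add atoms: carbon dioxide O=C=O
Why: Proposed new method: Ni(0)/DBU should couple the terminal C11=C13 π-bond of the allene oxidatively with CO2 to the allylnickel carboxylate 19 (new C11–C12 bond), whose σ-allyl form with nickel on C13 delivers C7 to the tethered C6 aldehyde through a six-membered Zimmerman–Traxler-type array (new C6–C7 bond); the closest known reaction type is the nickel(0)-promoted sequential coupling of terminal allenes, CO2 and aldehydes, known between molecules and for five- and six-membered ring closure, while the ring size has precedent in chromium-mediated allyl–aldehyde closures of germacrane rings. Only the ten-membered carbocycle closes here (the lactone follows in step 13), by γ-attack (SE2′) of the allylmetal, 10-exo-trig with respect to C6=O, because α-attack would need nickel on the hindered C7 and would give a twelve-membered ring. C7 is set by the C8 stereocentre: C8–H eclipses the C7=C11 bond (1,3-allylic strain with the C11 carboxylate), the OSiEt3 group lies anti to the forming bond and C9 takes the outside position, which is the ring torsion of 8α-substituted germacranolides, so C6 should add to the C7 face anti to O8. C6 is set relative to C7 by the chair array with the (E)-configured (syn) allylnickel and C5 equatorial, which should give the anti (H6/H7 trans) hydroxy acid needed for the trans-fused lactone. The step needs allene–CO2 coupling to beat nickel–enal chemistry (CO2 in large excess, the enal far down the chain), cyclisation to beat oligomerisation (high dilution, stoichiometric nickel), and survival of the enal geometry and silyl ethers (0 °C, amidine base only).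

**Step 13**
Reactants: 20 2-[(1S,2R,3Z,7Z,10S)-4-{[(tert-butyldiphenylsilyl)oxy]methyl}-2-hydroxy-8-methyl-10-[(triethylsilyl)oxy]cyclodeca-3,7-dien-1-yl]prop-2-enoic acid
Product: 21 (1(10)Z,4Z,6R,7S,8S)-15-[(tert-butyldiphenylsilyl)oxy]-8-[(triethylsilyl)oxy]germacra-1(10),4,11(13)-trien-12,6-olide
Conditions: DCC, DMAP (cat.), CH2Cl2, 0 °C → rt
Reagents that add atoms: none
Why: Steglich-type lactonisation of the γ-hydroxy acid (5-exo-trig acyl substitution by O6) should give the trans-fused α-methylene-γ-butyrolactone, and the silylated O8 cannot compete.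

**Step 14**
Reactants: 21 (1(10)Z,4Z,6R,7S,8S)-15-[(tert-butyldiphenylsilyl)oxy]-8-[(triethylsilyl)oxy]germacra-1(10),4,11(13)-trien-12,6-olide
Product: 22 (1(10)Z,4Z,6R,7R,8S)-15-[(tert-butyldiphenylsilyl)oxy]-8-hydroxygermacra-1(10),4,11(13)-trien-12,6-olide
Conditions: PPTS, MeOH/CH2Cl2, 0 °C
Reagents that add atoms: none
Why: mild acid methanolysis removes the secondary TES ether far faster than the primary TBDPS ether, and no acid-labile epoxide is present yet.

**Step 15**
Reactants: 23 [(tert-butyldimethylsilyl)oxy]acetaldehyde; 24 ethyl 2-(triphenyl-λ5-phosphanylidene)propanoate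
Product: 25 ethyl (2E)-4-[(tert-butyldimethylsilyl)oxy]-2-methylbut-2-enoate
Conditions: CH2Cl2, rt
Reagents that add atoms: none
Why: the Wittig reaction of a stabilised α-methyl ylide with an aldehyde is E-selective and gives the protected 4-hydroxytiglate skeleton.

**Step 16**
Reactants: 25 ethyl (2E)-4-[(tert-butyldimethylsilyl)oxy]-2-methylbut-2-enoate
Product: 26 (2E)-4-[(tert-butyldimethylsilyl)oxy]-2-methylbut-2-enoic acid
Conditions: LiOH, THF/H2O, 0 °C → rt; then 1 M HCl to pH 4
Reagents that add atoms: lithium hydroxide [Li+].[OH-]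
Why: saponification of the ethyl ester leaves the primary TBS ether and the olefin geometry intact.

**Step 17**
Reactants: 22 (1(10)Z,4Z,6R,7R,8S)-15-[(tert-butyldiphenylsilyl)oxy]-8-hydroxygermacra-1(10),4,11(13)-trien-12,6-olide; 26 (2E)-4-[(tert-butyldimethylsilyl)oxy]-2-methylbut-2-enoic acid
Product: 27 (1(10)Z,4Z,6R,7R,8R)-15-[(tert-butyldiphenylsilyl)oxy]germacra-1(10),4,11(13)-trien-12,6-olid-8-yl (2E)-4-[(tert-butyldimethylsilyl)oxy]-2-methylbut-2-enoate
Conditions: PPh3, DIAD, toluene, 0 °C → rt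
Reagents that add atoms: none
Why: Mitsunobu esterification displaces the alkoxyphosphonium at C8 by the carboxylate in an SN2 step, which inverts C8 from S to the R configuration of the target while attaching the side chain.

**Step 18**
Reactants: 27 (1(10)Z,4Z,6R,7R,8R)-15-[(tert-butyldiphenylsilyl)oxy]germacra-1(10),4,11(13)-trien-12,6-olid-8-yl (2E)-4-[(tert-butyldimethylsilyl)oxy]-2-methylbut-2-enoate
Product: 28 (1(10)Z,4Z,6R,7R,8R)-15-hydroxygermacra-1(10),4,11(13)-trien-12,6-olid-8-yl (2E)-4-hydroxy-2-methylbut-2-enoate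
Conditions: HF·pyridine, pyridine, THF, 0 °C → rt
Reagents that add atoms: none
Why: buffered HF·pyridine cleaves both primary silyl ethers without touching the ester, the lactone or the olefins.

**Step 19**
Reactants: 28 (1(10)Z,4Z,6R,7R,8R)-15-hydroxygermacra-1(10),4,11(13)-trien-12,6-olid-8-yl (2E)-4-hydroxy-2-methylbut-2-enoate
Product: 29 (1(10)Z,4S,5R,6S,7R,8R)-4,5-epoxy-15-hydroxygermacra-1(10),11(13)-dien-12,6-olid-8-yl (2E)-4-hydroxy-2-methylbut-2-enoate (target)
Conditions: VO(acac)2 (cat.), TBHP, CH2Cl2, 0 °C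
Reagents that add atoms: tert-butyl hydroperoxide CC(C)(C)OO
Why: vanadium-catalysed hydroxyl-directed epoxidation should touch only the electron-rich C4=C5 bond of the C15 allylic alcohol (the hydroxytiglate and methylene-lactone olefins are electron-poor, C1=C10 has no nearby hydroxyl); with C6–H eclipsing the olefin plane the ring (C7) shields the inner face, so oxygen is delivered to the outer face syn to O6, which sets C4 as S and C5 as R, and syn addition keeps C3 and C6 trans.

**Compound list**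
1 | 4-chlorobutanal | O=CCCCCl | starting material
2 | (2Z)-6-chloro-2-iodohex-2-ene | C/C(I)=C/CCCCl | intermediate
3 | (R)-glycidol, (2R)-oxiran-2-ylmethanol | OC[C@@H]1CO1 | starting material
4 | triethyl{[(2S)-oxiran-2-yl]methoxy}silane | CC[Si](CC)(CC)OC[C@@H]1CO1 | intermediate
5 | (2E)-6-chlorohex-2-en-2-yllithium (lithium cis to the chain, as iodine in 2) | C/C([Li])=C/CCCCl | intermediate
6 | (2S,4Z)-7-chloro-4-methyl-1-[(triethylsilyl)oxy]hept-4-en-2-ol | CC[Si](CC)(CC)OC[C@@H](O)C/C(C)=C\CCCCl | intermediate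
7 | (2S,4Z)-7-chloro-4-methyl-1,2-bis[(triethylsilyl)oxy]hept-4-ene | CC[Si](CC)(CC)OC[C@@H](O[Si](CC)(CC)CC)C/C(C)=C\CCCCl | intermediate
8 | methyl 4-hydroxybut-2-ynoate | COC(=O)C#CCO | starting material
9 | methyl 4-[(tert-butyldiphenylsilyl)oxy]but-2-ynoate | COC(=O)C#CCO[Si](c1ccccc1)(c1ccccc1)C(C)(C)C | intermediate
10 | alkylmagnesium chloride: [(3Z,6S)-4-methyl-6,7-bis(triethylsilyloxy)hept-3-en-1-yl]magnesium chloride | CC[Si](CC)(CC)OC[C@@H](O[Si](CC)(CC)CC)C/C(C)=C\CCC[Mg]Cl | intermediate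
11 | alkylcopper: [(3Z,6S)-4-methyl-6,7-bis(triethylsilyloxy)hept-3-en-1-yl]copper, present as its magnesium halide complex | CC[Si](CC)(CC)OC[C@@H](O[Si](CC)(CC)CC)C/C(C)=C\CCC[Cu] | intermediate
12 | methyl (2Z,6Z,9S)-3-{[(tert-butyldiphenylsilyl)oxy]methyl}-7-methyl-9,10-bis[(triethylsilyl)oxy]deca-2,6-dienoate | COC(=O)/C=C(\CO[Si](c1ccccc1)(c1ccccc1)C(C)(C)C)CC/C=C(C)\C[C@@H](CO[Si](CC)(CC)CC)O[Si](CC)(CC)CC | intermediate
13 | methyl (2Z,6Z,9S)-3-{[(tert-butyldiphenylsilyl)oxy]methyl}-7-methyl-10-oxo-9-[(triethylsilyl)oxy]deca-2,6-dienoate | COC(=O)/C=C(\CO[Si](c1ccccc1)(c1ccccc1)C(C)(C)C)CC/C=C(C)\C[C@@H](C=O)O[Si](CC)(CC)CC | intermediate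
14 | methyl (2Z,6Z,9S)-3-{[(tert-butyldiphenylsilyl)oxy]methyl}-7-methyl-9-[(triethylsilyl)oxy]undeca-2,6-dien-10-ynoate | COC(=O)/C=C(\CO[Si](c1ccccc1)(c1ccccc1)C(C)(C)C)CC/C=C(C)\C[C@@H](C#C)O[Si](CC)(CC)CC | intermediate
15 | propargylic dicyclohexylamine: methyl (2Z,6Z,9S)-3-{[(tert-butyldiphenylsilyl)oxy]methyl}-12-(dicyclohexylamino)-7-methyl-9-[(triethylsilyl)oxy]dodeca-2,6-dien-10-ynoate | COC(=O)/C=C(\CO[Si](c1ccccc1)(c1ccccc1)C(C)(C)C)CC/C=C(C)\C[C@@H](C#CCN(C1CCCCC1)C1CCCCC1)O[Si](CC)(CC)CC | intermediate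
16 | methyl (2Z,6Z,9S)-3-{[(tert-butyldiphenylsilyl)oxy]methyl}-7-methyl-9-[(triethylsilyl)oxy]dodeca-2,6,10,11-tetraenoate | COC(=O)/C=C(\CO[Si](c1ccccc1)(c1ccccc1)C(C)(C)C)CC/C=C(C)\C[C@@H](C=C=C)O[Si](CC)(CC)CC | intermediate
17 | (2Z,6Z,9S)-3-{[(tert-butyldiphenylsilyl)oxy]methyl}-7-methyl-9-[(triethylsilyl)oxy]dodeca-2,6,10,11-tetraen-1-ol | OC/C=C(\CO[Si](c1ccccc1)(c1ccccc1)C(C)(C)C)CC/C=C(C)\C[C@@H](C=C=C)O[Si](CC)(CC)CC | intermediate
18 | (2Z,6Z,9S)-3-{[(tert-butyldiphenylsilyl)oxy]methyl}-7-methyl-9-[(triethylsilyl)oxy]dodeca-2,6,10,11-tetraenal | O=C/C=C(\CO[Si](c1ccccc1)(c1ccccc1)C(C)(C)C)CC/C=C(C)\C[C@@H](C=C=C)O[Si](CC)(CC)CC | intermediate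
19 | allylnickel carboxylate: five-membered nickelalactone (Ni–O–C12(=O)–C11–C13H2) with exocyclic C11=C7, C8 S, chain as in 18, drawn without its DBU ligands | O=C1O[Ni]CC1=C[C@@H](O[Si](CC)(CC)CC)C/C(C)=C\CC/C(CO[Si](c2ccccc2)(c2ccccc2)C(C)(C)C)=C/C=O | intermediate
20 | 2-[(1S,2R,3Z,7Z,10S)-4-{[(tert-butyldiphenylsilyl)oxy]methyl}-2-hydroxy-8-methyl-10-[(triethylsilyl)oxy]cyclodeca-3,7-dien-1-yl]prop-2-enoic acid | C1/C(CO[Si](c3ccccc3)(c3ccccc3)C(C)(C)C)=C/[C@@H](O)[C@H](C(=C)C(=O)O)[C@@H](O[Si](CC)(CC)CC)C/C(C)=C\C1 | intermediate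
21 | (1(10)Z,4Z,6R,7S,8S)-15-[(tert-butyldiphenylsilyl)oxy]-8-[(triethylsilyl)oxy]germacra-1(10),4,11(13)-trien-12,6-olide (H6/H7 trans, 8-epi) | C1/C(CO[Si](c3ccccc3)(c3ccccc3)C(C)(C)C)=C/[C@H]2OC(=O)C(=C)[C@@H]2[C@@H](O[Si](CC)(CC)CC)C/C(C)=C\C1 | intermediate
22 | (1(10)Z,4Z,6R,7R,8S)-15-[(tert-butyldiphenylsilyl)oxy]-8-hydroxygermacra-1(10),4,11(13)-trien-12,6-olide | C1/C(CO[Si](c3ccccc3)(c3ccccc3)C(C)(C)C)=C/[C@H]2OC(=O)C(=C)[C@@H]2[C@@H](O)C/C(C)=C\C1 | intermediate
23 | [(tert-butyldimethylsilyl)oxy]acetaldehyde | CC(C)(C)[Si](C)(C)OCC=O | starting material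
24 | ethyl 2-(triphenyl-λ5-phosphanylidene)propanoate | CCOC(=O)C(C)=P(c1ccccc1)(c1ccccc1)c1ccccc1 | starting material
25 | ethyl (2E)-4-[(tert-butyldimethylsilyl)oxy]-2-methylbut-2-enoate | CCOC(=O)/C(C)=C/CO[Si](C)(C)C(C)(C)C | intermediate
26 | (2E)-4-[(tert-butyldimethylsilyl)oxy]-2-methylbut-2-enoic acid | OC(=O)/C(C)=C/CO[Si](C)(C)C(C)(C)C | intermediate
27 | (1(10)Z,4Z,6R,7R,8R)-15-[(tert-butyldiphenylsilyl)oxy]germacra-1(10),4,11(13)-trien-12,6-olid-8-yl (2E)-4-[(tert-butyldimethylsilyl)oxy]-2-methylbut-2-enoate | C1/C(CO[Si](c3ccccc3)(c3ccccc3)C(C)(C)C)=C/[C@H]2OC(=O)C(=C)[C@@H]2[C@H](OC(=O)/C(C)=C/CO[Si](C)(C)C(C)(C)C)C/C(C)=C\C1 | intermediate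
28 | (1(10)Z,4Z,6R,7R,8R)-15-hydroxygermacra-1(10),4,11(13)-trien-12,6-olid-8-yl (2E)-4-hydroxy-2-methylbut-2-enoate | C1/C(CO)=C/[C@H]2OC(=O)C(=C)[C@@H]2[C@H](OC(=O)/C(C)=C/CO)C/C(C)=C\C1 | intermediate
29 | (1(10)Z,4S,5R,6S,7R,8R)-4,5-epoxy-15-hydroxygermacra-1(10),11(13)-dien-12,6-olid-8-yl (2E)-4-hydroxy-2-methylbut-2-enoate | C=C1C(=O)O[C@H]2[C@H]1[C@H](OC(=O)/C(C)=C/CO)C/C(C)=C\CC[C@@]1(CO)O[C@H]21 | target

**Totals**
Total step count: 19. Longest linear sequence: 15 steps (1, 3, 4, 6–14, 17–19).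

**Steps most likely to fail**

1. Step 12 (labelled step). Nickel(0) may be diverted by the enal (π-complexation or reductive coupling), the allylnickel may be protonated or oligomerise before the medium ring closes, or C7 may be attacked on the wrong face. The fallback uses the known chromium-mediated ring closure of a 2-(bromomethyl)acrylate onto an enal; it sets out from 12 and comes back at 21. DIBAL-H reduction of 12 should give the C6 allylic alcohol F1. Swern oxidation with excess reagent should oxidise both the free alcohol and the primary TES ether to the C6,C7-dialdehyde F2. A Morita–Baylis–Hillman reaction (methyl acrylate, DABCO) at the more electrophilic saturated aldehyde should give the hydroxy acrylate F3 (mixture at the new carbinol). NBS/Me2S should convert it with allylic transposition into the (Z)-2-(bromomethyl)enoate F4. Nozaki–Hiyama–Kishi-type closure (CrCl2, THF, high dilution) should give the hydroxy ester F5 under the same C8 control as in step 12, and catalytic acid should close it to 21.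

2. Step 17. Displacement at the ring carbinol C8 needs a ring conformer in which O8 is anti to H7, so elimination or acyl transfer with retention may win. The fallback inverts by a redox pair and acylates without inversion; it sets out from 22 and comes back at 27. Dess–Martin oxidation should give the 8-ketone F6. Luche reduction (NaBH4, CeCl3, MeOH, −78 °C), with hydride entering from the open outer (α) face, should give the 8β-alcohol F7; the ketone must be handled cold and briefly because C7–H is acidic. Steglich esterification (DCC, DMAP) of F7 with 26 should then give 27.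

3. Step 19. Oxygen may be delivered to the inner face of C4=C5 if the macrocycle does not adopt the assumed conformation, or the olefins may compete. The fallback moves facial control from the substrate to the catalyst; it sets out from 28 and comes back at 29 with no new compound. A Katsuki–Sharpless epoxidation (Ti(OiPr)4, L-(+)-diethyl tartrate, TBHP, 4 Å sieves, CH2Cl2, −20 °C) is used, the tartrate enantiomer being the one that delivers oxygen to the bottom face of the C15 allylic alcohol drawn in the standard orientation, which is the (4S,5R) face.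

**Further compounds**
F1 | step 12 | (2Z,6Z,9S)-3-{[(tert-butyldiphenylsilyl)oxy]methyl}-7-methyl-9,10-bis[(triethylsilyl)oxy]deca-2,6-dien-1-ol | OC/C=C(\CO[Si](c1ccccc1)(c1ccccc1)C(C)(C)C)CC/C=C(C)\C[C@@H](CO[Si](CC)(CC)CC)O[Si](CC)(CC)CC
F2 | step 12 | (2Z,6Z,9S)-3-{[(tert-butyldiphenylsilyl)oxy]methyl}-7-methyl-9-[(triethylsilyl)oxy]deca-2,6-dienedial | O=C/C=C(\CO[Si](c1ccccc1)(c1ccccc1)C(C)(C)C)CC/C=C(C)\C[C@@H](C=O)O[Si](CC)(CC)CC
F3 | step 12 | methyl (4S,6Z,10Z)-10-{[(tert-butyldiphenylsilyl)oxy]methyl}-3-hydroxy-6-methyl-2-methylidene-12-oxo-4-[(triethylsilyl)oxy]dodeca-6,10-dienoate (both C3 epimers) | O=C/C=C(\CO[Si](c1ccccc1)(c1ccccc1)C(C)(C)C)CC/C=C(C)\C[C@H](O[Si](CC)(CC)CC)C(O)C(=C)C(=O)OC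
F4 | step 12 | methyl (2Z,4S,6Z,10Z)-2-(bromomethyl)-10-{[(tert-butyldiphenylsilyl)oxy]methyl}-6-methyl-12-oxo-4-[(triethylsilyl)oxy]dodeca-2,6,10-trienoate | O=C/C=C(\CO[Si](c1ccccc1)(c1ccccc1)C(C)(C)C)CC/C=C(C)\C[C@H](O[Si](CC)(CC)CC)/C=C(\CBr)C(=O)OC
F5 | step 12 | methyl 2-[(1S,2R,3Z,7Z,10S)-4-{[(tert-butyldiphenylsilyl)oxy]methyl}-2-hydroxy-8-methyl-10-[(triethylsilyl)oxy]cyclodeca-3,7-dien-1-yl]prop-2-enoate | C1/C(CO[Si](c3ccccc3)(c3ccccc3)C(C)(C)C)=C/[C@@H](O)[C@H](C(=C)C(=O)OC)[C@@H](O[Si](CC)(CC)CC)C/C(C)=C\C1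
F6 | step 17 | (1(10)Z,4Z,6R,7S)-15-[(tert-butyldiphenylsilyl)oxy]-8-oxogermacra-1(10),4,11(13)-trien-12,6-olide | C1/C(CO[Si](c3ccccc3)(c3ccccc3)C(C)(C)C)=C/[C@H]2OC(=O)C(=C)[C@@H]2C(=O)C/C(C)=C\C1
F7 | step 17 | (1(10)Z,4Z,6R,7R,8R)-15-[(tert-butyldiphenylsilyl)oxy]-8-hydroxygermacra-1(10),4,11(13)-trien-12,6-olide | C1/C(CO[Si](c3ccccc3)(c3ccccc3)C(C)(C)C)=C/[C@H]2OC(=O)C(=C)[C@@H]2[C@H](O)C/C(C)=C\C1
F0 | step 19 | none | none
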